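The earlier runs and the new flask are calculated from invented constants.

Take the two earlier runs at their flat ends and look for a number they share.

in all of them: starting material 0.10 M

| charge | reagent | second substrate | free catalyst | temperature | remark | time |
|---|---|---|---|---|---|---|
| ochre | 0.22 M | 0.020 M (fed, over 30 min) | 4.4 mM | −40 °C | run made earlier |  |
| blue | 0.15 M | 0.010 M (fed, over 30 min) | 4.4 mM | −40 °C | run made earlier |  |
| west | 0.150 M | 0.0200 M (fed, over 15 min) | 6.0 mM |  | at −10 °C throughout | 4.0 h |
| north-east | 0.150 M | 0.0200 M (fed, over 30 min) | 4.4 mM |  | at −40 °C until 30 min, from then on at −10 °C | 4.0 h |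

| run | time / h | target / % |
|---|---|---|
| ochre | 0.200 | 34 |
| ochre | 0.333 | 44 |
| ochre | 0.417 | 48 |
| ochre | 0.667 | 51 |
| ochre | 1.00 | 56 |
| ochre | 1.50 | 53 |
| ochre | 2.50 | 54 |
| blue | 0.133 | 24 |
| blue | 0.333 | 34 |
| blue | 0.667 | 40 |
| blue | 1.00 | 43 |
| blue | 1.33 | 42 |
| blue | 2.00 | 43 |
| blue | 2.50 | 43 |

(scatter of a reading: 2 percentage points)

* which one finishes higher in amount of target, in percent of the starting material charged ("neither" within 2 percentage points) (west / north-east / neither)
* amount of target at the end, in percent of the starting material charged, west
* amount of target at the end, in percent of the starting material charged, north-east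

- the earlier runs do not show what temperature does; that part of a forecast is a guess
- no earlier run changes the charge of free catalyst; that part of a forecast is a guess

Define the stop ratio as target divided by the product of starting material left and reagent left, all in mol per litre, on the flat end of a run. This is the equilibrium constant, if the plateau is an equilibrium. Reagent left is reckoned here as charge less target, since the share taken by the second substrate is unknown. The last readings give:

ochre: 7.07 L mol⁻¹

blue: 7.05 L mol⁻¹

These are readings with their scatter, but the two runs differ in reagent and in second substrate and still give nearly one ratio.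

Turn the question round: for west and north-east to part by more than 2 percentage points, what must be true? Both hold 0.150 M of reagent and end at −10 °C, so a shared ratio places them alike, whatever their path. One must therefore stop short of the ratio, with its free catalyst lost on the way.

The ochre run's first reading gives a time constant of approach:

12.1 min

That is 19.8 times shorter than the 4.0 h allowed, though it was read at −40 °C, and catalyst life at −10 °C is a guess. My own reckoning is therefore neither. The level is open: the earlier runs do not show what temperature does, and an unmoved ratio gives blue's 43 %.

The forecast differs: “The reaction simply stops, which points to the catalyst dying”. It puts north-east higher, with 38 % for west and 43 % for north-east.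

West ends at 14.5 % and north-east at 14.5 %, so the answer is neither. North-east held 37.9 % of target at 0.500 h and then fell back, and at the asked time the relaxation half-life of the target step, both ways together, is 0.128 h, short against 4.0 h. The stop ratio at the end of north-east, at −10 °C, reads:

1.40 L mol⁻¹

That stands 5.05 times below the ochre reading of 7.07 L mol⁻¹ at −40 °C.

    second substrate + reagent + free catalyst → free catalyst + second product (k = 0.170 L² mol⁻² s⁻¹, Ea = 37.0 kJ mol⁻¹)
    2 free catalyst → spent catalyst (k = 0.0220 L mol⁻¹ s⁻¹, Ea = 40.0 kJ mol⁻¹)
    starting material + reagent + free catalyst ⇌ free catalyst + target (K = 7.70 L mol⁻¹, k = 0.900 L² mol⁻² s⁻¹, Ea = 41.0 kJ mol⁻¹, ΔH = −29.0 kJ mol⁻¹)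
    (constants at −40 °C)

Take north-east with 0.38 M of reagent, suppose this neighbour uses as much reagent as north-east did, and divide the ochre stop ratio by the same fall:

reagent left = 0.351 M

ratio = 7.07 L mol⁻¹ / 5.05 = 1.40 L mol⁻¹

target = ratio × reagent left / (1 + ratio × reagent left) = 32.9 %

The computed flask gives 31.5 %.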